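Its constants are invented; the flask was simulated.

The flasks differ in temperature.

in all of them: substrate 0.39 M; reagent 1.95 M; free catalyst 70 mM; time 1.0 h
- Tuesday's: temperature 60 °C
- Sunday's: temperature 10 °C
- Saturday's: temperature 35 °C

    substrate + reagent + free catalyst → target + free catalyst, rate k1*[substrate]*[reagent]*[free catalyst]/(1 + ([substrate]/sat1)) (sat1 = 22 mM, k1 = 0.91 /M²/s, Ea1 = 49.0 kJ/mol)
    substrate + target → side product (k2 = 0.10 /M/s, Ea2 = 60.0 kJ/mol)
    free catalyst → spent catalyst A (k3 = 0.0011 /s, Ea3 = 85.0 kJ/mol)
    free catalyst → spent catalyst B (k4 = 1.2 × 10⁻⁶ /s, Ea4 = 109 kJ/mol)
    (constants at 35 °C)

- in percentages every species weighs as the substrate in it: one side product counts as two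
- all constants are for 35 °C and move with temperature by the activation energies

1. which flask leads in amount of target, in percent of the substrate charged ("all alike" within 1.5 percentage points) (Tuesday's / Sunday's / Saturday's / all alike)
2. how much target is there at the end, in percent of the substrate charged: Tuesday's
3. how much target is there at the end, in percent of the substrate charged: Sunday's
4. how much target is there at the end, in percent of the substrate charged: Saturday's

A bench rule treats a catalyst flooded with substrate as a pump with a fixed flow. The substrate charge stands 17.7 times above the saturation constant of 22 mM, so the first step is nearly zero-order in substrate. Its flow is the rate constant times reagent, free catalyst and that constant, with reagent and free catalyst held at their charges. In Sunday's flask this gives 0.505 mM/s, and the rule says the charge becomes target in 12.9 min.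

But the second step eats substrate and target together, at its rate constant times their product. It matches the pump when that product reaches flow over rate constant. I call the square root of this the meeting level, the amount at which substrate and target stand equal while the two steps run equally fast. In Sunday's flask, with the two rate constants taken at its temperature:

level = 0.200 M

The bench rule leaves this step out, so I set the charge against the level. Sunday's charge stands at 1.95 levels, so I do not trust the rule there and reckon the loss.

Dividing one rate by the other removes time, while free catalyst stays inside the level, where I hold it at its charge, as I do reagent. With s as substrate plus the saturation constant, the exact brake drops out of the equation: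

d(target)/ds = −(level² − s × target) / (level² + s × target)

I step this curve by hand from s at about twice the level, and target reaches about the level as s nears zero. The flask stops earlier, at s equal to the saturation constant, and the slope there is close to one. So:

target at the end ≈ level − saturation constant

Tuesday's, from a level of 0.141 M: 30.4%

Sunday's: 45.6%

Saturday's, from a level of 0.165 M: 36.7%

Leader: Sunday's, whose level is higher than the others.

In Tuesday's flask the catalyst lifetime of 75.4 s is longer than the pump time of 34.0 s by a factor of 2.22, so holding free catalyst at its charge is a rough step there.

The forecast named Sunday's, with 28%, 46% and 37% for Tuesday's, Sunday's and Saturday's, holding that “cooling favours target”.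

The simulation gives 27.5%, 45.0% and 36.3% in that order, and Sunday's leads.

Without the second step, Sunday's target climbs from 45.0% to 100%, so that step is the main reason for the loss. The level moves with the square root of the reagent, so at 1.57 M of reagent Sunday's level falls to 0.179 M, and I reckon a move of 5.3 percentage points. Sunday's run at that amount of reagent has moved by 5 points.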